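**Plan**
- Numbering used throughout: ring C1 (C=O), C2=C3, C4 (OMe), C5 (CH2), C6 (quaternary, allyl); side chain C7 (CHMe) and C8 (CH–O, aryl).
- Enabling feature: the γ-hydroxy ketone O–C8–C7–C6–C1(=O) and the 1,4-dioxygenated enone segment C1(=O)–C2=C3–C4(OMe) together are a hydrolysed 7-oxabicyclo[2.2.1]heptene ketal. This is a furan ring (C1–C4 plus the C4 oxygen) added across a C5=C6 alkene that is tied to the furan through the C8 oxygen.
- Bonds cut, in order: acetate C–O; the C4 methyl ether and the C1 ketal; C1–C6 and C4–C5 (the [4+2]); the furyl C1–O(C8) bond; the C6–allyl bond; the C7–C8 bond.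
- Forward: the open chain C5=C6(allyl)–C7–C8(OH)Ar is built (steps 1–4) and the furan is attached through oxygen (step 5). One thermal operation then closes the carbocycle and a temporary oxolane, and methanol opens the oxygen bridge (step 6). Methylation, ketal hydrolysis (which reopens the oxolane) and acetylation finish (steps 7–9).
- Stereochemistry: C7 from one enantiomer of but-3-yn-2-ol through anti SN2′ then anti SE2′; C8 from the syn-selective open transition state of the aldehyde addition; C6 and C4 together in the cycloaddition; the C4–O bond is never broken afterwards.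

Key step: step 6

Remark on the chemistry: the mixed ketals 12 and 13 are drawn as the cis-fused anomer expected from methanol entering anti to the departing bridge oxygen. The other anomer would serve equally, because this carbon becomes the C1 carbonyl in step 8.

Step 1
Reactants: 1 but-3-yn-2-ol, a single enantiomer whose handedness is selected to lead to 5
Product: 2 but-3-yn-2-yl methanesulfonate
Conditions: MsCl, Et3N, CH2Cl2, −78 to 0 °C
Reagents that add atoms: methanesulfonyl chloride, CS(=O)(=O)Cl
Why: O-Sulfonylation (mesylation) of a secondary alcohol that does not touch the C–O stereocentre, so the configuration is carried into 2.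

Step 2
Reactants: 2 but-3-yn-2-yl methanesulfonate
Product: 3 tributyl(buta-1,2-dien-1-yl)stannane
Conditions: Bu3SnH, LiN(iPr)2, THF, 0 °C; CuBr·SMe2, −78 °C; then 2, −78 °C
Reagents that add atoms: tributyltin hydride, CCCC[SnH](CCCC)CCCC
Why: Anti SN2′ substitution of a propargylic mesylate by a stannylcopper reagent, in which tin enters at the alkyne terminus on the face opposite the leaving group and so converts the carbinol centre into the allene axis.

Step 3
Reactants: 3 tributyl(buta-1,2-dien-1-yl)stannane, used as the enantiomer that gives the (1R,2S)-alcohol; 4 3,4,5-trimethoxybenzaldehyde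
Product: 5 (1R,2S)-2-methyl-1-(3,4,5-trimethoxyphenyl)but-3-yn-1-ol
Conditions: BF3·OEt2, CH2Cl2, −78 °C; aq. NaHCO3
Reagents that add atoms: none
Why: Lewis acid-promoted SE2′ addition of an allenylstannane to an aldehyde through an open transition state, in which the aldehyde carbon bonds to the methyl-bearing allene terminus anti to tin (with the selected enantiomer of 3 this sets C7 as S) and the open arrangement that keeps the aryl group away from the allene methyl favours the syn adduct (this sets C8 as R).

Step 4
Reactants: 5 (1R,2S)-2-methyl-1-(3,4,5-trimethoxyphenyl)but-3-yn-1-ol; 6 allyl bromide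
Product: 8 (1R,2S)-2-methyl-3-methylidene-1-(3,4,5-trimethoxyphenyl)hex-5-en-1-ol, via alkenylindium adduct 7 (not isolated)
Conditions: In powder, 6, DMF, rt, forming (C3H5)3In2Br3; then 5, 100 °C; 1 M HCl work-up
Reagents that add atoms: indium powder, [In] (kept only in intermediate 7, absent from 8)
Why: Allylindation (carbometallation) of the terminal alkyne, a reaction in which homopropargylic alcohols and simple 1-alkynes take the allyl group at the internal carbon and indium at the terminus by syn addition, followed by protonolysis of the C–In bond on acidic work-up; no stereocentre is formed or touched.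

Step 5
Reactants: 8 (1R,2S)-2-methyl-3-methylidene-1-(3,4,5-trimethoxyphenyl)hex-5-en-1-ol; 9 2-bromofuran
Product: 10 2-{[(1R,2S)-2-methyl-3-methylidene-1-(3,4,5-trimethoxyphenyl)hex-5-en-1-yl]oxy}furan
Conditions: [Pd(allyl)Cl]2 (cat.), RockPhos, Cs2CO3, 9 (3 equiv), toluene, 60 °C
Reagents that add atoms: none
Why: Palladium-catalysed C–O cross-coupling (Buchwald–Hartwig-type etherification) of a secondary alcohol with a heteroaryl bromide, in which the bulky biaryl phosphine speeds C–O reductive elimination relative to β-hydride elimination, the carbonate keeps the acid-labile 2-alkoxyfuran intact and the C8–O bond is not broken, so C8 keeps its configuration.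

Step 6
Reactants: 10 2-{[(1R,2S)-2-methyl-3-methylidene-1-(3,4,5-trimethoxyphenyl)hex-5-en-1-yl]oxy}furan
Product: 12 (2R,3S,3aR,5R,7aR)-7a-methoxy-3-methyl-3a-(prop-2-en-1-yl)-2-(3,4,5-trimethoxyphenyl)-2,3,3a,4,5,7a-hexahydro-1-benzofuran-5-ol, via bridged cycloadduct 11 (not isolated)
Conditions: MeOH–toluene (1:4), iPr2NEt (0.2 equiv), sealed tube, 130 °C; then PPTS (cat.), 0 °C, if bridge opening is incomplete
Reagents that add atoms: methanol, CO
Why: Proposed new method: on heating, the 2-alkoxyfuran (a diene whose HOMO is raised by the alkoxy donor) and the tethered 1,1-disubstituted alkene should join in a concerted, asynchronous thermal [4+2] cycloaddition, furan C2 bonding to C6 and furan C5 to the methylene C5, to give the bridged ketal 11, whose strained C1–O bridge bond then ionises with help from the tether oxygen so that methanol captures the C1 oxocarbenium ion as 12; this capture takes 11 out of the cycloaddition/cycloreversion equilibrium and should be faster than the 1,2-hydride shift from C4 that would leave a C4 ketone. The closest known reaction type is the intramolecular Diels–Alder and bridge-opening cascade of 2-amidofurans with homoallyl-type tethers (1,1-disubstituted alkenes included, which give quaternary ring-fusion carbons), together with intermolecular cycloadditions of 2-methoxyfuran followed by bridge opening; a 2-alkoxyfuran joined through an O–C–C tether to an unactivated alkene has not been shown to react this way. Two rings close at once in a type 1 intramolecular Diels–Alder reaction, the carbocycle C1–C6 as the six-membered cycloaddition ring and the oxolane O–C8–C7–C6–C1 as the fused five-membered tether ring, while the 1,4-oxygen bridge is only temporary. C6 is controlled by the three-atom tether, which can span C1 and C6 only on the exo side (syn to the oxygen bridge) and so turns the allyl group endo, and by the cis methyl and aryl groups on C7 and C8, which should take the face of the forming oxolane that points away from the endo allyl group; C4 follows from the suprafacial addition, its oxygen ending cis to the C7 branch and trans to allyl, and the C1 configuration is without consequence. The step needs π-facial selectivity relative to C7 and C8, which these tether substituents should supply (they also favour the reactive conformer through the Thorpe–Ingold effect), and site selectivity between the two alkenes, which is secured because addition to the allyl double bond would need a seven-membered tether ring. The amine keeps the medium non-acidic so that the furyl ether and the allylic ketal survive.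

Step 7
Reactants: 12 (2R,3S,3aR,5R,7aR)-7a-methoxy-3-methyl-3a-(prop-2-en-1-yl)-2-(3,4,5-trimethoxyphenyl)-2,3,3a,4,5,7a-hexahydro-1-benzofuran-5-ol
Product: 13 (2R,3S,3aR,5R,7aR)-5,7a-dimethoxy-3-methyl-3a-(prop-2-en-1-yl)-2-(3,4,5-trimethoxyphenyl)-2,3,3a,4,5,7a-hexahydro-1-benzofuran
Conditions: NaH, MeI, THF, 0 °C to rt
Reagents that add atoms: iodomethane, CI
Why: Williamson etherification of the only free hydroxyl group (C4–OH), the C8 oxygen and C1 being locked in the base-stable mixed ketal, with no bond to a stereocentre broken.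

Step 8
Reactants: 13 (2R,3S,3aR,5R,7aR)-5,7a-dimethoxy-3-methyl-3a-(prop-2-en-1-yl)-2-(3,4,5-trimethoxyphenyl)-2,3,3a,4,5,7a-hexahydro-1-benzofuran
Product: 14 megaphone, (4R,6R)-6-[(1R,2S)-1-hydroxy-1-(3,4,5-trimethoxyphenyl)propan-2-yl]-4-methoxy-6-(prop-2-en-1-yl)cyclohex-2-en-1-one
Conditions: PPTS, acetone–H2O (4:1), rt
Reagents that add atoms: water, O
Why: Acid-catalysed hydrolysis of the mixed cyclic ketal through the C1 oxocarbenium ion, which releases the conjugated C1 ketone and the C8 hydroxyl, deletes the anomeric centre and leaves C4, C6, C7 and C8 untouched under these mild conditions.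

Step 9
Reactants: 14 megaphone
Product: 15 megaphone acetate, (1R,2S)-2-[(1R,5R)-5-methoxy-2-oxo-1-(prop-2-en-1-yl)cyclohex-3-en-1-yl]-1-(3,4,5-trimethoxyphenyl)propyl acetate
Conditions: Ac2O, DMAP (cat.), pyridine, CH2Cl2, 0 °C to rt
Reagents that add atoms: acetic anhydride, CC(=O)OC(C)=O
Why: DMAP-catalysed acyl transfer from acetic anhydride to the secondary benzylic alcohol (esterification at oxygen), which retains the C8 configuration.

**Compound list**
1 | but-3-yn-2-ol (the single enantiomer that leads to 5; configuration of 1–3 not encoded in the SMILES) | C#CC(C)O | starting material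
2 | but-3-yn-2-yl methanesulfonate | C#CC(C)OS(C)(=O)=O | intermediate
3 | tributyl(buta-1,2-dien-1-yl)stannane | [H]C([Sn](CCCC)(CCCC)CCCC)=C=C([H])C | intermediate
4 | 3,4,5-trimethoxybenzaldehyde | O=Cc1cc(OC)c(OC)c(OC)c1 | starting material
5 | (1R,2S)-2-methyl-1-(3,4,5-trimethoxyphenyl)but-3-yn-1-ol (syn) | C#C[C@H](C)[C@@H](O)c1cc(OC)c(OC)c(OC)c1 | intermediate
6 | allyl bromide (3-bromoprop-1-ene) | C=CCBr | starting material
7 | alkenylindium adduct of 5, drawn in its simplest form as the (E)-alkenylindium dibromide: allyl on the internal carbon, InBr2 on the terminal carbon cis to allyl | C=CC/C(=C\[In](Br)Br)[C@H](C)[C@@H](O)c1cc(OC)c(OC)c(OC)c1 | intermediate (not isolated)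
8 | (1R,2S)-2-methyl-3-methylidene-1-(3,4,5-trimethoxyphenyl)hex-5-en-1-ol | C=CCC(=C)[C@H](C)[C@@H](O)c1cc(OC)c(OC)c(OC)c1 | intermediate
9 | 2-bromofuran | Brc1ccco1 | starting material
10 | 2-{[(1R,2S)-2-methyl-3-methylidene-1-(3,4,5-trimethoxyphenyl)hex-5-en-1-yl]oxy}furan | C=CCC(=C)[C@H](C)[C@@H](Oc1ccco1)c1cc(OC)c(OC)c(OC)c1 | intermediate
11 | bridged cycloadduct: 7-oxabicyclo[2.2.1]hept-2-ene ketal (oxygen bridging C1 and C4) with the allyl group endo on C6 and an oxolane O–C8–C7 fused exo across C1–C6, methyl and aryl cis on the oxolane | C=CC[C@]12C[C@@H]3C=C[C@]1(O3)O[C@@H](c4cc(OC)c(OC)c(OC)c4)[C@H]2C | intermediate (not isolated)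
12 | (2R,3S,3aR,5R,7aR)-7a-methoxy-3-methyl-3a-(prop-2-en-1-yl)-2-(3,4,5-trimethoxyphenyl)-2,3,3a,4,5,7a-hexahydro-1-benzofuran-5-ol (cis-fused methyl ketal, free C4 hydroxyl) | C=CC[C@]12C[C@@H](O)C=C[C@@]1(OC)O[C@@H](c3cc(OC)c(OC)c(OC)c3)[C@H]2C | intermediate
13 | (2R,3S,3aR,5R,7aR)-5,7a-dimethoxy-3-methyl-3a-(prop-2-en-1-yl)-2-(3,4,5-trimethoxyphenyl)-2,3,3a,4,5,7a-hexahydro-1-benzofuran | C=CC[C@]12C[C@@H](OC)C=C[C@@]1(OC)O[C@@H](c3cc(OC)c(OC)c(OC)c3)[C@H]2C | intermediate
14 | megaphone, (4R,6R)-6-[(1R,2S)-1-hydroxy-1-(3,4,5-trimethoxyphenyl)propan-2-yl]-4-methoxy-6-(prop-2-en-1-yl)cyclohex-2-en-1-one | C=CC[C@]1([C@H](C)[C@@H](O)c2cc(OC)c(OC)c(OC)c2)C[C@@H](OC)C=CC1=O | intermediate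
15 | megaphone acetate, (1R,2S)-2-[(1R,5R)-5-methoxy-2-oxo-1-(prop-2-en-1-yl)cyclohex-3-en-1-yl]-1-(3,4,5-trimethoxyphenyl)propyl acetate | C=CC[C@]1([C@H](C)[C@@H](OC(C)=O)c2cc(OC)c(OC)c(OC)c2)C[C@@H](OC)C=CC1=O | target

**Step count**
Total: 9 steps. Longest linear sequence: 9 steps, from 1 to 15; compounds 4, 6 and 9 are bought.

**Steps most likely to fail**

Step 6 (the proposed new method). Four things may go wrong:
- the unactivated alkene may add too slowly, so that the furyl ether decomposes first;
- cycloreversion may outpace capture by methanol;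
- the opened bridge may collapse by hydride shift to a C4 ketone;
- the facial preference set by the tether substituents may be too small.

The fallback uses known enolate chemistry, sets out from 5 and returns at 14.
- Ruthenium-catalysed cycloisomerisation–oxidation of the homopropargylic alcohol (CpRu(cod)Cl, tri(2-furyl)phosphine, N-hydroxysuccinimide, NaHCO3, DMF–H2O, 95 °C) should give the cis lactone (4S,5R)-4-methyl-5-(3,4,5-trimethoxyphenyl)oxolan-2-one F1. Its carbonyl carbon is C1 and its α-carbon is C6.
- Alkylation of the lithium enolate (LiN(iPr)2, THF–DMPU, −78 °C) with 2-(2-bromoethyl)-2-methyl-1,3-dioxolane and NaI, anti to the C7 methyl, should give the mono-alkylated ketal lactone F2.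
- A second enolate alkylation with allyl bromide, again anti to the methyl group, should set the quaternary C6 in the allylated ketal lactone F3.
- Ketal cleavage (1 M HCl, THF) should give the keto lactone F4.
- Dieckmann-type closure of the methyl ketone enolate onto the lactone carbonyl (LiN(SiMe3)2, THF, −78 to 0 °C) should give the hydroxy dione F5.
- Cyclodehydration (TsOH, toluene, reflux) should give the bicyclic vinylogous ester F6.
- Kinetic enolisation at C4 (LiN(iPr)2) and hydroxylation with 2-(phenylsulfonyl)-3-phenyloxaziridine, on the face opposite the angular allyl group, should give the C4 hydroxy vinylogous ester F7.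
- O-Methylation (MeOTf, 2,6-di-tert-butylpyridine) should give the C4 methoxy vinylogous ester F8.
- Reduction (iBu2AlH, toluene, −78 °C) should give the allylic alcohol F9.
- Dilute aqueous HCl should then hydrolyse the enol ether with loss of water (Stork–Danheiser transposition) to megaphone 14.

Step 5. The palladium alkoxide of this hindered benzylic alcohol may undergo β-hydride elimination to the ketone. C–O reductive elimination from an electron-rich furylpalladium complex may be slow. The acid-labile furyl ether may also be lost on isolation.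

The fallback sets out from 8 and returns at 10.
- The potassium alkoxide of 8 (KN(SiMe3)2, THF, −40 °C) should displace nitrite from methyl 5-nitrofuran-2-carboxylate by nucleophilic aromatic substitution, giving the furoate ether F10.
- Saponification (LiOH, THF–MeOH–H2O) should give the furoic acid F11.
- Silver-catalysed protodecarboxylation (Ag2CO3 cat., DMSO, 100 °C), the classical last stage of 2-alkoxyfuran syntheses, should give 10.

Step 4. Carbometallation may stall at the α-branched alkyne or leak to the linear regioisomer. Indium Lewis acids may also ionise the electron-rich benzylic C–O bond at 100 °C.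

The fallback sets out from 5 and returns at 8.
- Silylation (TBSCl, imidazole, DMF) should give the silyl ether of the alkynol F12.
- Markovnikov bromoboration with B-bromo-9-borabicyclo[3.3.1]nonane (CH2Cl2, 0 °C) and protonolysis with acetic acid should give the 2-bromoalkene silyl ether F13.
- Stille coupling with allyltributylstannane (Pd(PPh3)4, toluene, 90 °C) should give the silyl ether of the diene alcohol F14.
- Desilylation (Bu4NF, THF) should give 8.

Further compounds
F1 | step 6 | (4S,5R)-4-methyl-5-(3,4,5-trimethoxyphenyl)oxolan-2-one | O=C1C[C@H](C)[C@H](c2cc(OC)c(OC)c(OC)c2)O1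
F2 | step 6 | (3S,4S,5R)-4-methyl-3-[2-(2-methyl-1,3-dioxolan-2-yl)ethyl]-5-(3,4,5-trimethoxyphenyl)oxolan-2-one | O=C1[C@@H](CCC2(C)OCCO2)[C@H](C)[C@H](c3cc(OC)c(OC)c(OC)c3)O1
F3 | step 6 | (3S,4S,5R)-4-methyl-3-[2-(2-methyl-1,3-dioxolan-2-yl)ethyl]-3-(prop-2-en-1-yl)-5-(3,4,5-trimethoxyphenyl)oxolan-2-one | O=C1[C@](CC=C)(CCC2(C)OCCO2)[C@H](C)[C@H](c3cc(OC)c(OC)c(OC)c3)O1
F4 | step 6 | (3S,4S,5R)-4-methyl-3-(3-oxobutyl)-3-(prop-2-en-1-yl)-5-(3,4,5-trimethoxyphenyl)oxolan-2-one | O=C1[C@](CC=C)(CCC(C)=O)[C@H](C)[C@H](c3cc(OC)c(OC)c(OC)c3)O1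
F5 | step 6 | (S)-4-[(1R,2S)-1-hydroxy-1-(3,4,5-trimethoxyphenyl)propan-2-yl]-4-(prop-2-en-1-yl)cyclohexane-1,3-dione | C=CC[C@]1([C@H](C)[C@@H](O)c2cc(OC)c(OC)c(OC)c2)CCC(=O)CC1=O
F6 | step 6 | (2R,3S,3aS)-3-methyl-3a-(prop-2-en-1-yl)-2-(3,4,5-trimethoxyphenyl)-3,3a,4,5-tetrahydro-1-benzofuran-6(2H)-one | C=CC[C@]12CCC(=O)C=C1O[C@@H](c3cc(OC)c(OC)c(OC)c3)[C@H]2C
F7 | step 6 | (2R,3S,3aR,5R)-5-hydroxy-3-methyl-3a-(prop-2-en-1-yl)-2-(3,4,5-trimethoxyphenyl)-3,3a,4,5-tetrahydro-1-benzofuran-6(2H)-one | C=CC[C@]12C[C@@H](O)C(=O)C=C1O[C@@H](c3cc(OC)c(OC)c(OC)c3)[C@H]2C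
F8 | step 6 | (2R,3S,3aR,5R)-5-methoxy-3-methyl-3a-(prop-2-en-1-yl)-2-(3,4,5-trimethoxyphenyl)-3,3a,4,5-tetrahydro-1-benzofuran-6(2H)-one | C=CC[C@]12C[C@@H](OC)C(=O)C=C1O[C@@H](c3cc(OC)c(OC)c(OC)c3)[C@H]2C
F9 | step 6 | (2R,3S,3aR,5R)-5-methoxy-3-methyl-3a-(prop-2-en-1-yl)-2-(3,4,5-trimethoxyphenyl)-2,3,3a,4,5,6-hexahydro-1-benzofuran-6-ol, carbinol configuration at C6 of the benzofuran left open because both epimers converge | C=CC[C@]12C[C@@H](OC)C(O)C=C1O[C@@H](c3cc(OC)c(OC)c(OC)c3)[C@H]2C
F10 | step 5 | methyl 5-{[(1R,2S)-2-methyl-3-methylidene-1-(3,4,5-trimethoxyphenyl)hex-5-en-1-yl]oxy}furan-2-carboxylate | C=CCC(=C)[C@H](C)[C@@H](Oc1ccc(o1)C(=O)OC)c1cc(OC)c(OC)c(OC)c1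
F11 | step 5 | 5-{[(1R,2S)-2-methyl-3-methylidene-1-(3,4,5-trimethoxyphenyl)hex-5-en-1-yl]oxy}furan-2-carboxylic acid | C=CCC(=C)[C@H](C)[C@@H](Oc1ccc(o1)C(=O)O)c1cc(OC)c(OC)c(OC)c1
F12 | step 4 | tert-butyl(dimethyl){[(1R,2S)-2-methyl-1-(3,4,5-trimethoxyphenyl)but-3-yn-1-yl]oxy}silane | C#C[C@H](C)[C@@H](O[Si](C)(C)C(C)(C)C)c1cc(OC)c(OC)c(OC)c1
F13 | step 4 | {[(1R,2R)-3-bromo-2-methyl-1-(3,4,5-trimethoxyphenyl)but-3-en-1-yl]oxy}(tert-butyl)dimethylsilane | C=C(Br)[C@H](C)[C@@H](O[Si](C)(C)C(C)(C)C)c1cc(OC)c(OC)c(OC)c1
F14 | step 4 | tert-butyl(dimethyl){[(1R,2S)-2-methyl-3-methylidene-1-(3,4,5-trimethoxyphenyl)hex-5-en-1-yl]oxy}silane | C=CCC(=C)[C@H](C)[C@@H](O[Si](C)(C)C(C)(C)C)c1cc(OC)c(OC)c(OC)c1
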